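**Retrosynthetic overview**
1. The 1,2-dioxane is made last: the C11–O bond forms by transannular 6-exo SN2 attack of a C8 hydroperoxide (from perhydrolysis of a (7S,8R) cis-epoxide at C8) on an (11S) allylic chloride, followed by 7-O-acetylation.
2. Before that, the 14-membered carbocycle is closed at C11–C12 by an asymmetric Nozaki–Hiyama–Kishi reaction of a Z-vinyl iodide with the C11 aldehyde.
3. The cis-fused α-methylene-γ-butyrolactone (C1–C2 bond) comes first, by catalytic asymmetric 2-(methoxycarbonyl)allylation joining enal fragment A and allyl bromide fragment B; Shi epoxidation then sets C7/C8.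
4. Fragment A comes from mono-ozonolysis of 1,5-dimethylcycloocta-1,5-diene (gives the 7Z olefin) and Horner–Wadsworth–Emmons olefination (3E); fragment B from Stork–Zhao iodo-olefination (12Z) and Baylis–Hillman-type chemistry.
5. Ring order: γ-lactone, then oxirane (temporary), then 14-membered carbocycle, then 1,2-dioxane.

Assumption: cembrane numbering is used (ring C1–C14, C15 lactone α-carbon, C16 lactone carbonyl, C17 exocyclic methylene, C18/C19/C20 the methyls on C4/C8/C12); 1 (enriched in the 1,5-isomer), 6, the L-fructose-derived Shi ketone and both chiral ligands are taken as purchasable, and for each ligand the enantiomer that gives the stated sense is used (to be confirmed on a model substrate).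

**Route**

Step 1
Reactants: 1 (1Z,5Z)-1,5-dimethylcycloocta-1,5-diene
Product: 3 (Z)-9-hydroxy-6-methylnon-5-en-2-one, via keto aldehyde 2 (not isolated)
Conditions: O3 (0.9 equiv), CH2Cl2, −78 °C; Me2S, −78 °C → rt; then NaBH(OAc)3, rt
Reagents that add atoms: ozone, [O-][O+]=O
Why: Ozonolysis of one of the two equivalent ring olefins with sub-stoichiometric ozone and reductive work-up opens the ring while the surviving ring-derived olefin keeps its Z geometry (the future C7=C8), and NaBH(OAc)3 then reduces only the aldehyde (chemoselective hydride reduction), leaving the methyl ketone.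

Step 2
Reactants: 3 (Z)-9-hydroxy-6-methylnon-5-en-2-one
Product: 4 (2E,6Z)-10-hydroxy-N-methoxy-N,3,7-trimethyldeca-2,6-dienamide
Conditions: (EtO)2P(O)CH2C(O)N(OMe)Me (2.5 equiv), NaH, THF, 0 → 60 °C; 2E isomer separated by chromatography
Reagents that add atoms: diethyl [2-(methoxy(methyl)amino)-2-oxoethyl]phosphonate, CCOP(=O)(CC(=O)N(C)OC)OCC
Why: Horner–Wadsworth–Emmons olefination of the methyl ketone (the alkoxide is a spectator) gives the 2E enamide as the major isomer (about 5:1 expected), which fixes the 3E olefin of the target.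

Step 3
Reactants: 4 (2E,6Z)-10-hydroxy-N-methoxy-N,3,7-trimethyldeca-2,6-dienamide
Product: 5 (2E,6Z)-10-hydroxy-3,7-dimethyldeca-2,6-dienal (fragment A)
Conditions: i-Bu2AlH (2.2 equiv), THF, −78 °C
Reagents that add atoms: none
Why: Hydride reduction of the Weinreb amide stops at the aldehyde through the stable aluminium chelate (one equivalent is consumed by the free alcohol), giving the E-enal without touching either olefin.

Step 4
Reactants: 6 3-[(tert-butyldimethylsilyl)oxy]propanal
Product: 7 (Z)-tert-butyl[(4-iodopent-3-en-1-yl)oxy]dimethylsilane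
Conditions: [Ph3PCH2CH3]I, n-BuLi, THF, 0 °C; I2, −78 °C; NaN(SiMe3)2, −20 °C; then 6, −78 °C
Reagents that add atoms: ethyltriphenylphosphonium iodide, CC[P+](c1ccccc1)(c1ccccc1)c1ccccc1.[I-]; iodine, II
Why: Stork–Zhao-type Wittig olefination with the α-iodo ylide Ph3P=C(I)CH3 gives the Z-2-iodoalkene (iodine cis to the chain), which later becomes the 12Z olefin with C11 cis to C14.

Step 5
Reactants: 7 (Z)-tert-butyl[(4-iodopent-3-en-1-yl)oxy]dimethylsilane
Product: 8 (Z)-4-iodopent-3-en-1-ol
Conditions: n-Bu4NF, THF, 0 °C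
Reagents that add atoms: none
Why: Fluoride-mediated desilylation frees the primary alcohol without affecting the vinyl iodide.

Step 6
Reactants: 8 (Z)-4-iodopent-3-en-1-ol
Product: 9 (Z)-4-iodopent-3-enal
Conditions: DMP, NaHCO3, CH2Cl2, 0 °C; used at once
Reagents that add atoms: none
Why: Buffered Dess–Martin oxidation gives the β,γ-unsaturated aldehyde under non-basic conditions, so the olefin does not move into conjugation.

Step 7
Reactants: 9 (Z)-4-iodopent-3-enal
Product: 10 methyl (Z)-3-hydroxy-6-iodo-2-methylidenehept-5-enoate (racemic)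
Conditions: methyl propiolate, i-Bu2AlH, N-methylmorpholine N-oxide, THF, 0 °C; then 9, 0 °C → rt
Reagents that add atoms: methyl propiolate, C#CC(=O)OC
Why: Vinylalumination (a fast Morita–Baylis–Hillman surrogate): the α-aluminoacrylate from hydroalumination of the propiolate adds to the sensitive aldehyde within minutes, and the racemic carbinol centre is erased in the next step.

Step 8
Reactants: 10 methyl (Z)-3-hydroxy-6-iodo-2-methylidenehept-5-enoate
Product: 11 methyl (2Z,5Z)-2-(bromomethyl)-6-iodohepta-2,5-dienoate (fragment B)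
Conditions: PBr3, Et2O, −10 °C
Reagents that add atoms: phosphorus tribromide, BrP(Br)Br
Why: SN2′ bromination of the Baylis–Hillman alcohol gives the thermodynamically preferred Z-2-(bromomethyl)alk-2-enoate (side chain cis to CH2Br), the geometry needed for a syn-selective allylation.

Step 9
Reactants: 5 (2E,6Z)-10-hydroxy-3,7-dimethyldeca-2,6-dienal; 11 methyl (2Z,5Z)-2-(bromomethyl)-6-iodohepta-2,5-dienoate
Product: 13 (4S,5S)-5-[(1E,5Z)-9-hydroxy-2,6-dimethylnona-1,5-dien-1-yl]-4-[(Z)-3-iodobut-2-en-1-yl]-3-methylideneoxolan-2-one, via hydroxy ester 12 (not isolated)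
Conditions: CrCl2 (10 mol %, nickel-free), (R,R)-1,8-bis(4-isopropyloxazolin-2-yl)-3,6-diphenylcarbazole (12 mol %), Mn powder, Cp2ZrCl2, THF, rt; then p-TsOH (cat.), CH2Cl2, rt
Reagents that add atoms: none
Why: Catalytic asymmetric Nozaki–Hiyama-type 2-(alkoxycarbonyl)allylation: the geometry-locked Z-allylchromium (ligand-bound trivalent chromium, turned over by manganese) adds through a closed chair transition state to the Re face of the enal chosen by the ligand, giving the syn adduct with C1 and C2 both S, and acid closes the cis-fused α-methylene-γ-butyrolactone; without nickel the vinyl iodide is inert to divalent chromium.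

Step 10
Reactants: 13 (4S,5S)-5-[(1E,5Z)-9-hydroxy-2,6-dimethylnona-1,5-dien-1-yl]-4-[(Z)-3-iodobut-2-en-1-yl]-3-methylideneoxolan-2-one
Product: 14 (4S,5S)-5-[(E)-4-[(2S,3R)-3-(3-hydroxypropyl)-3-methyloxiran-2-yl]-2-methylbut-1-en-1-yl]-4-[(Z)-3-iodobut-2-en-1-yl]-3-methylideneoxolan-2-one
Conditions: L-fructose-derived Shi ketone (1 equiv), KHSO5 (as 2KHSO5·KHSO4·K2SO4), NaHCO3, MeCN/H2O, pH ≈ 8, 0 °C
Reagents that add atoms: potassium peroxymonosulfate, [K+].[O-]S(=O)(=O)OO
Why: Shi asymmetric epoxidation: the chiral dioxirane oxidises only the isolated electron-rich 7Z olefin (C3=C4 is deactivated by the allylic acyloxy group; the iodoalkene and the acrylate are electron-poor) through the spiro transition state, giving the (7S,8R) cis-epoxide under reagent control.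

Step 11
Reactants: 14 (4S,5S)-5-[(E)-4-[(2S,3R)-3-(3-hydroxypropyl)-3-methyloxiran-2-yl]-2-methylbut-1-en-1-yl]-4-[(Z)-3-iodobut-2-en-1-yl]-3-methylideneoxolan-2-one
Product: 15 (4S,5S)-5-[(E)-4-[(2S,3R)-3-methyl-3-(3-oxopropyl)oxiran-2-yl]-2-methylbut-1-en-1-yl]-4-[(Z)-3-iodobut-2-en-1-yl]-3-methylideneoxolan-2-one
Conditions: DMP, NaHCO3, CH2Cl2, 0 °C
Reagents that add atoms: none
Why: Buffered Dess–Martin oxidation of the only free hydroxyl gives the C11 aldehyde, and the neutral medium preserves the epoxide and the lactone.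

Step 12
Reactants: 15 (4S,5S)-5-[(E)-4-[(2S,3R)-3-methyl-3-(3-oxopropyl)oxiran-2-yl]-2-methylbut-1-en-1-yl]-4-[(Z)-3-iodobut-2-en-1-yl]-3-methylideneoxolan-2-one
Product: 16 (1S,2S,3E,7S,8R,11R,12Z)-7,8-epoxy-11-hydroxycembra-3,12,15(17)-trien-16,2-olide
Conditions: CrCl2 (4 equiv), (S)-N-[2-(4-isopropyl-4,5-dihydrooxazol-2-yl)-6-methylphenyl]methanesulfonamide (4.4 equiv), Et3N, NiCl2 (cat.), THF/MeCN, rt, 2 mM, slow addition
Reagents that add atoms: none
Why: Intramolecular Nozaki–Hiyama–Kishi coupling at high dilution: zerovalent nickel inserts into the vinyl iodide with retention of the Z geometry, transmetalation gives an alkenyl species of trivalent chromium that adds only to the aldehyde to close the 14-membered ring, and the chiral sulfonamide ligand directs attack to give the 11R carbinol.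

Step 13
Reactants: 16 (1S,2S,3E,7S,8R,11R,12Z)-7,8-epoxy-11-hydroxycembra-3,12,15(17)-trien-16,2-olide
Product: 17 (1S,2S,3E,7S,8R,11S,12Z)-11-chloro-7,8-epoxycembra-3,12,15(17)-trien-16,2-olide
Conditions: PPh3, Cl3CC(O)CCl3, CH2Cl2, 0 °C
Reagents that add atoms: hexachloroacetone, ClC(Cl)(Cl)C(=O)C(Cl)(Cl)Cl
Why: Appel-type chlorination under neutral conditions converts the secondary allylic alcohol into the chloride by SN2 with inversion (11R to 11S) and little allylic transposition, without opening the epoxide.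

Step 14
Reactants: 17 (1S,2S,3E,7S,8R,11S,12Z)-11-chloro-7,8-epoxycembra-3,12,15(17)-trien-16,2-olide
Product: 18 (1S,2S,3E,7S,8S,11S,12Z)-11-chloro-8-hydroperoxy-7-hydroxycembra-3,12,15(17)-trien-16,2-olide
Conditions: H2O2 (anhydrous, in Et2O, 10 equiv), H3PMo12O40 (cat.), Et2O, rt
Reagents that add atoms: hydrogen peroxide, OO
Why: Acid-catalysed perhydrolysis of the epoxide: hydrogen peroxide attacks the activated oxirane at the more substituted carbon C8 with inversion, giving the 8S tertiary hydroperoxide and the 7S alcohol (C7–O bond untouched), and the substrate has no internal oxygen nucleophile that could compete.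

Step 15
Reactants: 18 (1S,2S,3E,7S,8S,11S,12Z)-11-chloro-8-hydroperoxy-7-hydroxycembra-3,12,15(17)-trien-16,2-olide
Product: 19 (1S,2S,3E,7S,8S,11R,12Z)-8,11-epidioxy-7-hydroxycembra-3,12,15(17)-trien-16,2-olide
Conditions: Cs2CO3, DMF, 0 °C, 5 mM
Reagents that add atoms: none
Why: Intramolecular Williamson-type alkylation of the hydroperoxide (6-exo-tet): carbonate deprotonates only the far more acidic hydroperoxide, and the peroxy anion displaces the allylic chloride across the ring with inversion (11S to 11R), closing the 1,2-dioxane with C7 and C12 cis as in the target.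

Step 16
Reactants: 19 (1S,2S,3E,7S,8S,11R,12Z)-8,11-epidioxy-7-hydroxycembra-3,12,15(17)-trien-16,2-olide
Product: 20 (1S,2S,3E,7S,8S,11R,12Z)-7-acetoxy-8,11-epidioxycembra-3,12,15(17)-trien-16,2-olide (target)
Conditions: Ac2O, pyridine, DMAP (cat.), CH2Cl2, 0 °C → rt
Reagents that add atoms: acetic anhydride, CC(=O)OC(C)=O
Why: DMAP-catalysed acetylation of the only hydroxyl (7-OH) under mild conditions leaves the dialkyl peroxide and the α-methylene lactone intact and gives the target.

**Compound list**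
1 | (1Z,5Z)-1,5-dimethylcycloocta-1,5-diene | C/C1=C/CC/C(C)=C\CC1 | starting material
2 | (Z)-4-methyl-8-oxonon-4-enal | O=CCC/C(C)=C\CCC(C)=O | intermediate (not isolated)
3 | (Z)-9-hydroxy-6-methylnon-5-en-2-one | OCCC/C(C)=C\CCC(C)=O | intermediate
4 | (2E,6Z)-10-hydroxy-N-methoxy-N,3,7-trimethyldeca-2,6-dienamide | OCCC/C(C)=C\CC/C(C)=C/C(=O)N(C)OC | intermediate
5 | (2E,6Z)-10-hydroxy-3,7-dimethyldeca-2,6-dienal | OCCC/C(C)=C\CC/C(C)=C/C=O | intermediate
6 | 3-[(tert-butyldimethylsilyl)oxy]propanal | O=CCCO[Si](C)(C)C(C)(C)C | starting material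
7 | (Z)-tert-butyl[(4-iodopent-3-en-1-yl)oxy]dimethylsilane | C/C(I)=C/CCO[Si](C)(C)C(C)(C)C | intermediate
8 | (Z)-4-iodopent-3-en-1-ol | C/C(I)=C/CCO | intermediate
9 | (Z)-4-iodopent-3-enal | C/C(I)=C/CC=O | intermediate
10 | methyl (Z)-3-hydroxy-6-iodo-2-methylidenehept-5-enoate (racemic) | C=C(C(=O)OC)C(O)C/C=C(/C)I | intermediate
11 | methyl (2Z,5Z)-2-(bromomethyl)-6-iodohepta-2,5-dienoate | BrC/C(C(=O)OC)=C\C/C=C(/C)I | intermediate
12 | methyl (3S,4S,5E,9Z)-4,13-dihydroxy-3-[(Z)-3-iodobut-2-en-1-yl]-6,10-dimethyl-2-methylidenetrideca-5,9-dienoate | C=C(C(=O)OC)[C@H](C/C=C(/C)I)[C@@H](O)/C=C(\C)CC/C=C(/C)CCCO | intermediate (not isolated)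
13 | (4S,5S)-5-[(1E,5Z)-9-hydroxy-2,6-dimethylnona-1,5-dien-1-yl]-4-[(Z)-3-iodobut-2-en-1-yl]-3-methylideneoxolan-2-one | C=C1C(=O)O[C@@H](/C=C(\C)CC/C=C(/C)CCCO)[C@H]1C/C=C(/C)I | intermediate
14 | (4S,5S)-5-[(E)-4-[(2S,3R)-3-(3-hydroxypropyl)-3-methyloxiran-2-yl]-2-methylbut-1-en-1-yl]-4-[(Z)-3-iodobut-2-en-1-yl]-3-methylideneoxolan-2-one | C=C1C(=O)O[C@@H](/C=C(\C)CC[C@@H]2O[C@]2(C)CCCO)[C@H]1C/C=C(/C)I | intermediate
15 | (4S,5S)-5-[(E)-4-[(2S,3R)-3-methyl-3-(3-oxopropyl)oxiran-2-yl]-2-methylbut-1-en-1-yl]-4-[(Z)-3-iodobut-2-en-1-yl]-3-methylideneoxolan-2-one | C=C1C(=O)O[C@@H](/C=C(\C)CC[C@@H]2O[C@]2(C)CCC=O)[C@H]1C/C=C(/C)I | intermediate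
16 | (1S,2S,3E,7S,8R,11R,12Z)-7,8-epoxy-11-hydroxycembra-3,12,15(17)-trien-16,2-olide | C=C1C(=O)O[C@H]2/C=C(\C)CC[C@@H]3O[C@]3(C)CC[C@@H](O)/C(C)=C\C[C@@H]12 | intermediate
17 | (1S,2S,3E,7S,8R,11S,12Z)-11-chloro-7,8-epoxycembra-3,12,15(17)-trien-16,2-olide | C=C1C(=O)O[C@H]2/C=C(\C)CC[C@@H]3O[C@]3(C)CC[C@H](Cl)/C(C)=C\C[C@@H]12 | intermediate
18 | (1S,2S,3E,7S,8S,11S,12Z)-11-chloro-8-hydroperoxy-7-hydroxycembra-3,12,15(17)-trien-16,2-olide | C=C1C(=O)O[C@H]2/C=C(\C)CC[C@H](O)[C@@](C)(OO)CC[C@H](Cl)/C(C)=C\C[C@@H]12 | intermediate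
19 | (1S,2S,3E,7S,8S,11R,12Z)-8,11-epidioxy-7-hydroxycembra-3,12,15(17)-trien-16,2-olide | C=C1C(=O)O[C@H]2/C=C(\C)CC[C@H](O)[C@]3(C)CC[C@@H](OO3)/C(C)=C\C[C@@H]12 | intermediate
20 | (1S,2S,3E,7S,8S,11R,12Z)-7-acetoxy-8,11-epidioxycembra-3,12,15(17)-trien-16,2-olide | C=C1C(=O)O[C@H]2/C=C(\C)CC[C@H](OC(C)=O)[C@]3(C)CC[C@@H](OO3)/C(C)=C\C[C@@H]12 | target

**Totals**
Total step count: 16. Longest linear sequence: 13 steps (steps 4–8, then 9–16, starting from 6); the other branch is 11 steps (steps 1–3, then 9–16).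

**The three steps most likely to fail**

Step 9 (asymmetric, syn-selective allylation). The combination of a γ-substituted 2-(methoxycarbonyl)allyl bromide, an enal and ligand control of the face may give low syn selectivity or low enantioselectivity. The fallback sets out from 10 and comes back at 13. Acetylation (Ac2O, DMAP) gives the Baylis–Hillman acetate F1. Copper-catalysed SN2′ borylation (B2pin2, CuCl cat., LiOt-Bu, THF, 0 °C) gives the E-allylboronate F2, which has the same olefin geometry as 11. A chiral phosphoric acid ((R)-TRIP, or its enantiomer if needed for Re-face delivery; toluene, rt) then catalyses allylboration of 5 through a closed six-membered transition state to the same syn hydroxy ester 12, and p-TsOH closes it to 13. No low-valent metal is involved, and the closed transition state of the boron reagent makes the syn outcome more secure.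

Step 12 (macrocyclisation and C11 configuration). The ring closure may be low-yielding, the ligand may not control C11 in a macrocyclic setting, and the chromium alkoxide sits close to the epoxide. The fallback sets out from 15 and comes back at 16. Ligand-free Nozaki–Hiyama–Kishi closure (CrCl2, NiCl2 cat., DMSO, rt, 2 mM) gives the 11-epimeric alcohols F3. Buffered Dess–Martin oxidation converts both epimers into the single Z-enone F4. Reagent-controlled reduction ((S)-Me-CBS oxazaborolidine, catecholborane, toluene, −78 °C; the alkenyl group acts as the large substituent) then delivers the 11R alcohol 16.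

Step 15 (transannular peroxide closure). The peroxy anion may eliminate or attack in the SN2′ sense, and the β-hydroxy hydroperoxide may fragment under base. The fallback reverses the polarity; it sets out from 17 and comes back at 19. The allylic chloride is displaced intermolecularly, with inversion, by the anion of 2-methoxypropan-2-yl hydroperoxide (CsOH, DMF, 0 °C) to give the 11R peroxyketal F5. Mild acid (AcOH/THF/H2O, rt) unmasks the 11R allylic hydroperoxide F6. Its distal oxygen then opens the epoxide 6-exo at the tertiary carbon C8 with inversion (camphorsulfonic acid cat., CH2Cl2, 0 °C), giving 19 with the same C7, C8 and C11 configurations as the main route.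

**Further compounds**
F1 | step 9 | methyl (Z)-3-acetoxy-6-iodo-2-methylidenehept-5-enoate (racemic) | C=C(C(=O)OC)C(OC(C)=O)C/C=C(/C)I
F2 | step 9 | methyl (2E,5Z)-6-iodo-2-[(4,4,5,5-tetramethyl-1,3,2-dioxaborolan-2-yl)methyl]hepta-2,5-dienoate | CC1(C)OB(C/C(C(=O)OC)=C\C/C=C(/C)I)OC1(C)C
F3 | step 12 | (1S,2S,3E,7S,8R,11RS,12Z)-7,8-epoxy-11-hydroxycembra-3,12,15(17)-trien-16,2-olide (11-epimer mixture) | C=C1C(=O)O[C@H]2/C=C(\C)CC[C@@H]3O[C@]3(C)CCC(O)/C(C)=C\C[C@@H]12
F4 | step 12 | (1S,2S,3E,7S,8R,12Z)-7,8-epoxy-11-oxocembra-3,12,15(17)-trien-16,2-olide | C=C1C(=O)O[C@H]2/C=C(\C)CC[C@@H]3O[C@]3(C)CCC(=O)/C(C)=C\C[C@@H]12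
F5 | step 15 | (1S,2S,3E,7S,8R,11R,12Z)-7,8-epoxy-11-[(2-methoxypropan-2-yl)peroxy]cembra-3,12,15(17)-trien-16,2-olide | C=C1C(=O)O[C@H]2/C=C(\C)CC[C@@H]3O[C@]3(C)CC[C@@H](OOC(C)(C)OC)/C(C)=C\C[C@@H]12
F6 | step 15 | (1S,2S,3E,7S,8R,11R,12Z)-7,8-epoxy-11-hydroperoxycembra-3,12,15(17)-trien-16,2-olide | C=C1C(=O)O[C@H]2/C=C(\C)CC[C@@H]3O[C@]3(C)CC[C@@H](OO)/C(C)=C\C[C@@H]12
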